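Atom numbers: C1 carbinol carbon, C2=C3 alkene, C4 ketone, C5 spiro carbon, C6/C7 methylenes, C8 ether carbon, O9 ring oxygen. Everything hinges on making the O9–C5 bond of the oxolane ring last. C5 lies α to the C4 carbonyl but is bonded to oxygen, so an enol carbon and a hydroxyl, two donors, must be joined; taking electrons from the C4/C5 silyl dienol ether at an anode turns C5 into the acceptor. In a single operation the C8 tertiary alcohol closes the spiro tetrahydrofuran, sets the C5 stereocentre and hands back the cyclopentenone. The substrate is a 2-(triisopropylsilyloxy)cyclopentadiene with ethynyl (latent acetyl) and triethylsilyloxy groups on C1 and the phytol-derived (S)-hydroxyalkyl chain on C5.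

Key step: step 12

Remark: the target as drawn is (1S,5R,8S) in this numbering, with C1–OH trans to C5–O9, so the L-(+)-tartrate epoxide of phytol is needed; C1 is made without control relative to C8, so 14–18 are expected as about equal mixtures of C1 epimers (SMILES show the epimer that leads on), the other ring centres of 12 and 14–17 are mixtures that converge at 18, and the unwanted C1 series is removed by chromatography after step 12.

Step 1
Reactants: 1 2,3-dimethylmaleic anhydride
Product: 2 5-hydroxy-3,4,5-trimethylfuran-2(5H)-one (racemic)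
Conditions: MeMgBr (1.05 equiv), THF, −78 → −20 °C; aq. HCl
Reagents that add atoms: methylmagnesium bromide, C[Mg]Br
Why: Grignard mono-addition to a cyclic anhydride should stop at the keto carboxylate, which closes to the γ-hydroxybutenolide on acidification; the new centre is racemic and is destroyed in step 2.

Step 2
Reactants: 2 5-hydroxy-3,4,5-trimethylfuran-2(5H)-one
Product: 3 3,4-dimethyl-5-methylidenefuran-2(5H)-one
Conditions: TsOH (cat.), toluene, reflux, Dean–Stark
Reagents that add atoms: none
Why: Acid-catalysed dehydration of the hydroxybutenolide can only place the new double bond exocyclic, giving the 4-ylidenebutenolide (enol lactone).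

Step 3
Reactants: 3 3,4-dimethyl-5-methylidenefuran-2(5H)-one
Product: 5 4,5-dimethylcyclopent-4-ene-1,3-dione, via keto ester 4 (not isolated)
Conditions: NaOMe (1.1 equiv), MeOH, 0 °C → rt; aq. HCl
Reagents that add atoms: none
Why: Methoxide opens the enol lactone to the ketone enolate of 4, which closes by Dieckmann-type acylation (the base-induced ylidenebutenolide to cyclopent-4-ene-1,3-dione rearrangement), driven by the stabilised dione anion; the former exocyclic carbon becomes C5.

Step 4
Reactants: 6 natural (E,7R,11R)-phytol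
Product: 7 [(2S,3S)-3-methyl-3-[(4R,8R)-4,8,12-trimethyltridecyl]oxiran-2-yl]methanol ((2S,3S)-2,3-epoxyphytol)
Conditions: Ti(OiPr)4 (10 mol%), L-(+)-diethyl tartrate (12 mol%), t-BuOOH, 4 Å MS, CH2Cl2, −20 °C
Reagents that add atoms: tert-butyl hydroperoxide, CC(C)(C)OO
Why: Sharpless asymmetric epoxidation of the E-allylic alcohol; the L-(+)-tartrate ligand delivers oxygen to the face that gives the (2S,3S)-epoxide (as with geraniol), which fixes the later C8 centre by reagent control.

Step 5
Reactants: 7 (2S,3S)-2,3-epoxyphytol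
Product: 8 (3S,7R,11R)-3,7,11,15-tetramethylhexadecane-1,3-diol
Conditions: NaAlH2(OCH2CH2OMe)2, THF, 0 °C → rt; aq. NaOH
Reagents that add atoms: none
Why: Hydroxyl-directed reductive opening of a 2,3-epoxy alcohol: the alkoxyaluminate delivers hydride to C2, so the C3–O bond and its configuration are untouched and the 1,3-diol with the tertiary (S)-carbinol results.

Step 6
Reactants: 8 (3S,7R,11R)-3,7,11,15-tetramethylhexadecane-1,3-diol
Product: 9 (3S,7R,11R)-3-hydroxy-3,7,11,15-tetramethylhexadecanal
Conditions: TEMPO (10 mol%), PhI(OAc)2 (1.1 equiv), CH2Cl2, rt; used crude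
Reagents that add atoms: none
Why: Oxoammonium (TEMPO) oxidation is selective for the primary alcohol, stops at the aldehyde and cannot touch the tertiary alcohol.

Step 7
Reactants: 5 4,5-dimethylcyclopent-4-ene-1,3-dione; 9 (3S,7R,11R)-3-hydroxy-3,7,11,15-tetramethylhexadecanal
Product: 11 2-[(3S,7R,11R)-3-hydroxy-3,7,11,15-tetramethylhexadecyl]-4,5-dimethylcyclopent-4-ene-1,3-dione, via alkylidene dione 10 (not isolated)
Conditions: L-proline (20 mol%), diethyl 2,6-dimethyl-1,4-dihydropyridine-3,5-dicarboxylate (Hantzsch ester, 1.1 equiv), CH2Cl2, rt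
Reagents that add atoms: none
Why: Organocatalytic reductive alkylation of an acidic cyclic 1,3-dione: Knoevenagel condensation at C5 followed by transfer hydrogenation of the alkylidene dione by the dihydropyridine forms C5–C6 as a clean C-monoalkylation, a mode that excludes O-alkylation and double alkylation.

Step 8
Reactants: 11 2-[(3S,7R,11R)-3-hydroxy-3,7,11,15-tetramethylhexadecyl]-4,5-dimethylcyclopent-4-ene-1,3-dione
Product: 12 (2S)-7a-methoxy-2,6,7-trimethyl-2-[(4R,8R)-4,8,12-trimethyltridecyl]-2,3,4,4a-tetrahydrocyclopenta[b]pyran-5(7aH)-one (C4 methyl ketal closed onto the C8 oxygen; ring-junction diastereomers)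
Conditions: HC(OMe)3 (3 equiv), CSA (5 mol%), MeOH, rt; Et3N quench
Reagents that add atoms: trimethyl orthoformate, COC(OC)OC
Why: Acid-catalysed mixed ketalisation of a δ-hydroxy ketone: the C8 hydroxyl adds to either of the two equivalent ring carbonyls (six-membered hemiketal) and methoxy exchange fixes it, which masks the C4 carbonyl, the C8 hydroxyl and the 1,3-dione acidity of C5–H at once; the ring-junction centres are uncontrolled and are erased later.

Step 9
Reactants: 12 bicyclic methyl ketal; 13 trimethylsilylacetylene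
Product: 15 triethyl({(2S)-7a-methoxy-2,6,7-trimethyl-5-[(trimethylsilyl)ethynyl]-2-[(4R,8R)-4,8,12-trimethyltridecyl]-2,3,4,4a,5,7a-hexahydrocyclopenta[b]pyran-5-yl}oxy)silane (C1 epimers), via lithium alkoxide 14 (not isolated)
Conditions: 13, n-BuLi, THF, −78 °C; 12, −78 → −20 °C; then Et3SiOTf, −78 → 0 °C
Reagents that add atoms: triethylsilyl trifluoromethanesulfonate, CC[Si](CC)(CC)OS(=O)(=O)C(F)(F)F
Why: 1,2-Addition of a lithium acetylide to the only free ketone (C1), then O-silylation of the tertiary alkoxide in the same flask, which should be much faster than activation of the ketal at low temperature; C1 is formed as both epimers relative to C8, and the bulky silyl ether is chosen to steer step 12.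

Step 10
Reactants: 15 silyl ether of the alkynyl ketal
Product: 17 4-ethynyl-5-[(3S,7R,11R)-3-hydroxy-3,7,11,15-tetramethylhexadecyl]-2,3-dimethyl-4-[(triethylsilyl)oxy]cyclopent-2-en-1-one (diastereomers at the two ring sp3 centres), via terminal alkyne ketal 16 (not isolated)
Conditions: K2CO3, MeOH, rt; then 1 M aq. HCl, THF, 0 °C
Reagents that add atoms: water, O
Why: Methanolysis of the alkynyl C–Si bond, then acid hydrolysis of the allylic mixed ketal, which ionises far more readily than the hindered tertiary silyl ether, frees the C4 ketone and the C8 hydroxyl while C1–O stays protected, so the two tertiary alcohols are differentiated without a separate protection step.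

Step 11
Reactants: 17 hydroxy ketone
Product: 18 (3S,7R,11R)-1-{5-ethynyl-3,4-dimethyl-5-[(triethylsilyl)oxy]-2-[(triisopropylsilyl)oxy]cyclopenta-1,3-dien-1-yl}-3,7,11,15-tetramethylhexadecan-3-ol (C1 epimers)
Conditions: iPr3SiOTf (1.3 equiv), Et3N (3 equiv), CH2Cl2, −78 → 0 °C
Reagents that add atoms: triisopropylsilyl trifluoromethanesulfonate, CC(C)[Si](OS(=O)(=O)C(F)(F)F)(C(C)C)C(C)C
Why: Soft enolisation (silyl triflate and amine) of the cyclopentenone can only go toward C5, giving the conjugated silyl dienol ether and erasing the C5 centre; the very bulky silyl triflate should leave the tertiary C8 alcohol free, and C1 without hydrogen blocks 1,5-hydrogen shifts in the diene.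

Step 12
Reactants: 18 silyl dienol ether with free C8 hydroxyl
Product: 19 (2S,5R,9S)-9-ethynyl-2,7,8-trimethyl-9-[(triethylsilyl)oxy]-2-[(4R,8R)-4,8,12-trimethyltridecyl]-1-oxaspiro[4.4]non-7-en-6-one
Conditions: reticulated vitreous carbon anode, platinum cathode, undivided cell, constant current (2.2 F/mol), LiClO4 (0.1 M), 2,6-lutidine, MeOH/THF 1:4, rt; chromatography
Reagents that add atoms: none
Why: Removal of one electron from the silyloxydiene at the carbon anode should give a radical cation that the C8 hydroxyl traps at C5; a second electron is then taken from the allyl radical spread over C2, C3 and C4, and methanol strips the triisopropylsilyl group so that the C2=C3–C4=O enone reappears. The closest known reaction type is the anodic coupling of enol ether and silyl enol ether radical cations with tethered alcohols to give tetrahydrofurans, which tolerates tertiary alcohols and fully substituted carbons. The tetrahydrofuran ring (O9, C5, C6, C7, C8) closes in the 5-exo-trig mode, which also settles the site of attack, since C3 or C2 could only be reached through a seven- or eight-membered ring. The new stereocentre C5 is controlled by the adjacent quaternary C1: oxygen should enter anti to the bulky, non-hydrogen-bonding triethylsilyl ether and syn to the rod-like ethynyl group, which also keeps the C1–O and C5–O9 dipoles apart and gives the trans C1–O/C5–O9 relationship. The step needs chemoselective oxidation (the silyloxydiene has by far the lowest oxidation potential; alkyne, silyl ether and alcohol are inert), ring closure faster than capture by methanol (five-membered closure, little methanol, 2,6-lutidine as proton sink) and face selectivity (secured by the C1 substituents). The C1 epimer in 18 should cyclise in the same sense to the (2S,5S,9R) isomer, which is removed by chromatography.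

Step 13
Reactants: 19 spiro ethynyl ketone
Product: 20 (2S,5R,9S)-9-acetyl-2,7,8-trimethyl-9-[(triethylsilyl)oxy]-2-[(4R,8R)-4,8,12-trimethyltridecyl]-1-oxaspiro[4.4]non-7-en-6-one
Conditions: Ph3PAuNTf2 (5 mol%), H2O (5 equiv), 1,4-dioxane, 60 °C
Reagents that add atoms: water, O
Why: Monovalent-gold-catalysed Markovnikov hydration of the terminal alkyne gives the methyl ketone; the neighbouring C4 carbonyl can only assist delivery of water to the internal alkyne carbon, and no stereocentre is touched.

Step 14
Reactants: 20 silyl-protected methyl ketone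
Product: 21 α-tocospiro A, (2S,5R,9S)-9-acetyl-9-hydroxy-2,7,8-trimethyl-2-[(4R,8R)-4,8,12-trimethyltridecyl]-1-oxaspiro[4.4]non-7-en-6-one
Conditions: HF·pyridine, pyridine, THF, 0 °C → rt
Reagents that add atoms: none
Why: Fluoride-mediated desilylation under weakly acidic conditions avoids a free C1 alkoxide, which could open the C1–C5 bond by retro-aldol reaction, so C1 and C5 keep their configuration.

Compound list
1 | 2,3-dimethylmaleic anhydride | CC1=C(C)C(=O)OC1=O | starting material
2 | 5-hydroxy-3,4,5-trimethylfuran-2(5H)-one (racemic) | CC1=C(C)C(C)(O)OC1=O | intermediate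
3 | 3,4-dimethyl-5-methylidenefuran-2(5H)-one | CC1=C(C)C(=C)OC1=O | intermediate
4 | methyl (2Z)-2,3-dimethyl-4-oxopent-2-enoate (formed as its ketone enolate, not isolated) | COC(=O)/C(C)=C(/C)C(C)=O | intermediate
5 | 4,5-dimethylcyclopent-4-ene-1,3-dione | CC1=C(C)C(=O)CC1=O | intermediate
6 | natural (E,7R,11R)-phytol | CC(C)CCC[C@@H](C)CCC[C@@H](C)CCC/C(C)=C/CO | starting material
7 | [(2S,3S)-3-methyl-3-[(4R,8R)-4,8,12-trimethyltridecyl]oxiran-2-yl]methanol | OC[C@@H]1O[C@@]1(C)CCC[C@H](C)CCC[C@H](C)CCCC(C)C | intermediate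
8 | (3S,7R,11R)-3,7,11,15-tetramethylhexadecane-1,3-diol | OCC[C@@](C)(O)CCC[C@H](C)CCC[C@H](C)CCCC(C)C | intermediate
9 | (3S,7R,11R)-3-hydroxy-3,7,11,15-tetramethylhexadecanal | O=CC[C@@](C)(O)CCC[C@H](C)CCC[C@H](C)CCCC(C)C | intermediate
10 | 2-[(3S,7R,11R)-3-hydroxy-3,7,11,15-tetramethylhexadecylidene]-4,5-dimethylcyclopent-4-ene-1,3-dione (not isolated) | CC1=C(C)C(=O)C(=CC[C@@](C)(O)CCC[C@H](C)CCC[C@H](C)CCCC(C)C)C1=O | intermediate
11 | 2-[(3S,7R,11R)-3-hydroxy-3,7,11,15-tetramethylhexadecyl]-4,5-dimethylcyclopent-4-ene-1,3-dione | CC1=C(C)C(=O)C(CC[C@@](C)(O)CCC[C@H](C)CCC[C@H](C)CCCC(C)C)C1=O | intermediate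
12 | (2S)-7a-methoxy-2,6,7-trimethyl-2-[(4R,8R)-4,8,12-trimethyltridecyl]-2,3,4,4a-tetrahydrocyclopenta[b]pyran-5(7aH)-one (ring-junction diastereomers) | COC12O[C@@](C)(CCC[C@H](C)CCC[C@H](C)CCCC(C)C)CCC1C(=O)C(C)=C2C | intermediate
13 | trimethylsilylacetylene | C#C[Si](C)(C)C | starting material
14 | lithium (2S)-7a-methoxy-2,6,7-trimethyl-5-[(trimethylsilyl)ethynyl]-2-[(4R,8R)-4,8,12-trimethyltridecyl]-2,3,4,4a,5,7a-hexahydrocyclopenta[b]pyran-5-olate (C1 epimers, productive one shown; not isolated) | [Li+].[O-][C@@]1(C#C[Si](C)(C)C)C(C)=C(C)C2(OC)O[C@@](C)(CCC[C@H](C)CCC[C@H](C)CCCC(C)C)CCC12 | intermediate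
15 | triethyl({(2S)-7a-methoxy-2,6,7-trimethyl-5-[(trimethylsilyl)ethynyl]-2-[(4R,8R)-4,8,12-trimethyltridecyl]-2,3,4,4a,5,7a-hexahydrocyclopenta[b]pyran-5-yl}oxy)silane (C1 epimers, productive one shown) | CC[Si](CC)(CC)O[C@@]1(C#C[Si](C)(C)C)C(C)=C(C)C2(OC)O[C@@](C)(CCC[C@H](C)CCC[C@H](C)CCCC(C)C)CCC12 | intermediate
16 | triethyl({(2S)-5-ethynyl-7a-methoxy-2,6,7-trimethyl-2-[(4R,8R)-4,8,12-trimethyltridecyl]-2,3,4,4a,5,7a-hexahydrocyclopenta[b]pyran-5-yl}oxy)silane (C1 epimers, productive one shown; not isolated) | CC[Si](CC)(CC)O[C@@]1(C#C)C(C)=C(C)C2(OC)O[C@@](C)(CCC[C@H](C)CCC[C@H](C)CCCC(C)C)CCC12 | intermediate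
17 | 4-ethynyl-5-[(3S,7R,11R)-3-hydroxy-3,7,11,15-tetramethylhexadecyl]-2,3-dimethyl-4-[(triethylsilyl)oxy]cyclopent-2-en-1-one (C1 epimers, productive one shown; C5 unfixed) | CC[Si](CC)(CC)O[C@@]1(C#C)C(C)=C(C)C(=O)C1CC[C@@](C)(O)CCC[C@H](C)CCC[C@H](C)CCCC(C)C | intermediate
18 | (3S,7R,11R)-1-{5-ethynyl-3,4-dimethyl-5-[(triethylsilyl)oxy]-2-[(triisopropylsilyl)oxy]cyclopenta-1,3-dien-1-yl}-3,7,11,15-tetramethylhexadecan-3-ol (C1 epimers, productive one shown: C1 configured as in the target) | CC[Si](CC)(CC)O[C@@]1(C#C)C(C)=C(C)C(O[Si](C(C)C)(C(C)C)C(C)C)=C1CC[C@@](C)(O)CCC[C@H](C)CCC[C@H](C)CCCC(C)C | intermediate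
19 | (2S,5R,9S)-9-ethynyl-2,7,8-trimethyl-9-[(triethylsilyl)oxy]-2-[(4R,8R)-4,8,12-trimethyltridecyl]-1-oxaspiro[4.4]non-7-en-6-one | C#C[C@]1(O[Si](CC)(CC)CC)C(C)=C(C)C(=O)[C@@]12CC[C@](C)(CCC[C@H](C)CCC[C@H](C)CCCC(C)C)O2 | intermediate
20 | (2S,5R,9S)-9-acetyl-2,7,8-trimethyl-9-[(triethylsilyl)oxy]-2-[(4R,8R)-4,8,12-trimethyltridecyl]-1-oxaspiro[4.4]non-7-en-6-one | CC(=O)[C@]1(O[Si](CC)(CC)CC)C(C)=C(C)C(=O)[C@@]12CC[C@](C)(CCC[C@H](C)CCC[C@H](C)CCCC(C)C)O2 | intermediate
21 | α-tocospiro A, (2S,5R,9S)-9-acetyl-9-hydroxy-2,7,8-trimethyl-2-[(4R,8R)-4,8,12-trimethyltridecyl]-1-oxaspiro[4.4]non-7-en-6-one | CC(=O)[C@]1(O)C(C)=C(C)C(=O)[C@@]12CC[C@](C)(CCC[C@H](C)CCC[C@H](C)CCCC(C)C)O2 | target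

Total step count: 14. Longest linear sequence: 11 steps (steps 1–3 then 7–14; the phytol branch, steps 4–6 then 7–14, is equally long).

Steps most likely to fail

Step 12. The oxygen may enter C5 on the face of the C1 silyl ether, methanol may capture the radical cation before ring closure, or the dienol ether may simply be desilylated back to ketone 17. The fallback keeps the same bond but uses a two-electron chemical oxidant. From 18, PhI(OAc)2 with BF3·OEt2 and 2,6-di-tert-butylpyridine in CH2Cl2 at −40 °C should bind the enol oxygen to trivalent iodine. The C8 hydroxyl then attacks C5 as iodobenzene leaves; this is the established hypervalent-iodine α-oxygenation of silyl enol ethers, run intramolecularly. The route is rejoined directly at 19 and no further compound is made on the way (F0).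

Step 7. Aldehyde 9 may undergo retro-aldol cleavage or dehydration under amine catalysis, or hydride transfer to the alkylidene dione may be slow. The fallback forms C5–C6 by alkylation. It sets out from diol 8, which is converted with I2, PPh3 and imidazole in CH2Cl2 at 0 °C (Appel-type iodination of the primary alcohol only) into (3S,7R,11R)-1-iodo-3,7,11,15-tetramethylhexadecan-3-ol F1. The potassium salt of dione 5 (K2CO3, DMF, 40 °C, excess 5) is then C-alkylated by F1. O-Alkylation would create an antiaromatic alkoxycyclopentadienone and is disfavoured, and carbonate does not deprotonate the tertiary alcohol. This gives 11, where the route is rejoined.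

Step 11. Silylation of the C8 hydroxyl may compete, or enolisation at the hindered C5–H may be sluggish. The fallback masks the alcohol and uses a preformed enolate. From 17, N-(trimethylsilyl)imidazole in CH2Cl2 at rt gives 4-ethynyl-2,3-dimethyl-5-{(3S,7R,11R)-3,7,11,15-tetramethyl-3-[(trimethylsilyl)oxy]hexadecyl}-4-[(triethylsilyl)oxy]cyclopent-2-en-1-one F2. Deprotonation with KN(SiMe3)2 (1.0 equiv, THF, −78 °C) and trapping with iPr3SiOTf gives triethyl[(1-ethynyl-2,3-dimethyl-5-{(3S,7R,11R)-3,7,11,15-tetramethyl-3-[(trimethylsilyl)oxy]hexadecyl}-4-[(triisopropylsilyl)oxy]cyclopenta-2,4-dien-1-yl)oxy]silane F3. K2CO3 in MeOH at 0 °C should then cleave only the trimethylsilyl ether and return 18.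

Further compounds
F0 | step 12 | none | none
F1 | step 7 | (3S,7R,11R)-1-iodo-3,7,11,15-tetramethylhexadecan-3-ol | ICC[C@@](C)(O)CCC[C@H](C)CCC[C@H](C)CCCC(C)C
F2 | step 11 | 4-ethynyl-2,3-dimethyl-5-{(3S,7R,11R)-3,7,11,15-tetramethyl-3-[(trimethylsilyl)oxy]hexadecyl}-4-[(triethylsilyl)oxy]cyclopent-2-en-1-one | CC[Si](CC)(CC)O[C@@]1(C#C)C(C)=C(C)C(=O)C1CC[C@@](C)(O[Si](C)(C)C)CCC[C@H](C)CCC[C@H](C)CCCC(C)C
F3 | step 11 | triethyl[(1-ethynyl-2,3-dimethyl-5-{(3S,7R,11R)-3,7,11,15-tetramethyl-3-[(trimethylsilyl)oxy]hexadecyl}-4-[(triisopropylsilyl)oxy]cyclopenta-2,4-dien-1-yl)oxy]silane | CC[Si](CC)(CC)O[C@@]1(C#C)C(C)=C(C)C(O[Si](C(C)C)(C(C)C)C(C)C)=C1CC[C@@](C)(O[Si](C)(C)C)CCC[C@H](C)CCC[C@H](C)CCCC(C)C
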